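**Strategy.** Everything rests on cutting the dihydropyran ring of the 2,2-dimethylchroman fused to ring B (C3'–C4') back to an ortho-quinone methide and isobutene. The key step, a thermal inverse-demand hetero-Diels–Alder reaction, closes this ring in one operation by bonding the benzylic methylene C4 to C3 (together with O1–C2) and gives the chroman at its final oxidation level. It exploits the ortho pairing of the ring-B ether oxygen with the benzylic carbon and the gem-dimethyl carbon C2. Its precursor is merely the phenolic Mannich base of vanillin. Bromination/Stille prenylation, a Claisen-derived 3-(1,1-dimethylallyl)acetophenone, chalcone condensation and Algar–Flynn–Oyamada oxidation complete the flavonol.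

Key step: step 2

Remark: the target has no stereocentre; the E-alkene of 16 and the racemic centres of 13 and 17 are transient. Fragment numbering below uses chroman numbering for the ring-B building block.

**Step 1**
Reactants: 1 vanillin
Product: 2 3-[(dimethylamino)methyl]-4-hydroxy-5-methoxybenzaldehyde
Conditions: Me2NH (40% aq), CH2O (37% aq), EtOH, reflux
Reagents that add atoms: dimethylamine CNC; formaldehyde C=O
Why: Phenolic Mannich reaction, in which the iminium ion attacks the only free position ortho to the phenol (the para position carries the formyl group).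

**Step 2**
Reactants: 2 3-[(dimethylamino)methyl]-4-hydroxy-5-methoxybenzaldehyde; 3 isobutene
Product: 5 8-methoxy-2,2-dimethylchroman-6-carbaldehyde, via ortho-quinone methide 4 (not isolated)
Conditions: isobutene (large excess), PhMe, sealed steel vessel, 180 °C
Reagents that add atoms: none
Why: On heating, the Mannich base 2 should lose dimethylamine by 1,4-elimination through its phenoxide/ammonium zwitterion to give the electron-poor ortho-quinone methide 4, which isobutene traps in an inverse-electron-demand hetero-Diels–Alder reaction. The closest known reaction type is the thermal [4+2] cycloaddition of Mannich-base-derived ortho-quinone methides with 1,1-disubstituted alkenes, as used for 2,2-dialkylchromans of the tocopherol type. The dihydropyran ring is closed in a [4+2] mode: the alkene CH2 bonds to the exocyclic methylene (the C3–C4 bond) and the tertiary alkene carbon bonds to the carbonyl oxygen (O1–C2) in an asynchronous, rearomatising transition state. No stereocentre is formed. The step needs regioselectivity, secured by the polarisation of both partners (nucleophilic CH2 terminus onto the electrophilic methylene, positive charge developing on the tertiary carbon next to oxygen), and chemoselectivity over self-cycloaddition of 4, secured by its low stationary concentration in a large excess of isobutene; the formyl group lowers the LUMO of 4 and so helps an unactivated alkene to react.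

**Step 3**
Reactants: 5 8-methoxy-2,2-dimethylchroman-6-carbaldehyde
Product: 6 5-bromo-8-methoxy-2,2-dimethylchroman-6-carbaldehyde
Conditions: Br2 (1.05 equiv), NaOAc, AcOH, rt
Reagents that add atoms: bromine BrBr
Why: Electrophilic aromatic bromination para to the methoxy group (C5), by analogy with veratraldehyde giving 6-bromoveratraldehyde; the acetate buffer protects the tertiary chroman ether from HBr.

**Step 4**
Reactants: 6 5-bromo-8-methoxy-2,2-dimethylchroman-6-carbaldehyde; 7 tributyl(3-methylbut-2-en-1-yl)stannane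
Product: 8 8-methoxy-2,2-dimethyl-5-(3-methylbut-2-en-1-yl)chroman-6-carbaldehyde
Conditions: Pd(PPh3)4 (5 mol %), DMF, 100 °C
Reagents that add atoms: none
Why: Migita–Kosugi–Stille coupling, in which oxidative addition of the aldehyde-activated aryl bromide to zerovalent palladium, transmetalation and reductive elimination at the less hindered terminus of the η3-prenyl ligand should give the linear prenyl arene.

**Step 5**
Reactants: 8 8-methoxy-2,2-dimethyl-5-(3-methylbut-2-en-1-yl)chroman-6-carbaldehyde
Product: 9 8-hydroxy-2,2-dimethyl-5-(3-methylbut-2-en-1-yl)chroman-6-carbaldehyde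
Conditions: NaSEt (4 equiv), DMF, 130 °C; then HCl (aq, 1 M), 0 °C
Reagents that add atoms: none
Why: Thiolate demethylation of the aryl methyl ether by SN2 attack at the methyl carbon, which leaves the tertiary chroman ether, the prenyl alkene and the non-enolisable aldehyde untouched.

**Step 6**
Reactants: 10 2,4,6-trihydroxyacetophenone; 11 prenyl bromide
Product: 12 1-{2,6-dihydroxy-4-[(3-methylbut-2-en-1-yl)oxy]phenyl}ethan-1-one
Conditions: K2CO3 (1.0 equiv), acetone, reflux
Reagents that add atoms: none
Why: Williamson etherification at the 4-OH, the most acidic hydroxyl and the only one not hydrogen-bonded to the acetyl group.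

**Step 7**
Reactants: 12 1-{2,6-dihydroxy-4-[(3-methylbut-2-en-1-yl)oxy]phenyl}ethan-1-one
Product: 14 1-[2,4,6-trihydroxy-3-(2-methylbut-3-en-2-yl)phenyl]ethan-1-one, via Claisen dienone 13 (not isolated)
Conditions: PhNEt2, 190 °C, Ar
Reagents that add atoms: none
Why: Aromatic Claisen rearrangement: the [3,3] shift with allyl inversion delivers the 1,1-dimethylallyl group to either of the two equivalent ortho carbons, the para carbon is blocked by the acetyl group so no Cope migration to a para product can compete, and dienone 13 rearomatises by tautomerisation.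

**Step 8**
Reactants: 14 1-[2,4,6-trihydroxy-3-(2-methylbut-3-en-2-yl)phenyl]ethan-1-one
Product: 15 1-[2-hydroxy-4,6-bis(methoxymethoxy)-3-(2-methylbut-3-en-2-yl)phenyl]ethan-1-one
Conditions: MOMCl (2.1 equiv), K2CO3, acetone, 0 °C to rt
Reagents that add atoms: chloromethyl methyl ether COCCl
Why: O-Alkylation to the MOM ethers: the non-chelated 4-OH reacts first and, of the two chelated ortho hydroxyls, the 6-OH remote from the tertiary alkyl group reacts next, leaving the 2-OH that is both chelated and buttressed by the 1,1-dimethylallyl group.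

**Step 9**
Reactants: 15 1-[2-hydroxy-4,6-bis(methoxymethoxy)-3-(2-methylbut-3-en-2-yl)phenyl]ethan-1-one; 9 8-hydroxy-2,2-dimethyl-5-(3-methylbut-2-en-1-yl)chroman-6-carbaldehyde
Product: 16 (E)-1-[2-hydroxy-4,6-bis(methoxymethoxy)-3-(2-methylbut-3-en-2-yl)phenyl]-3-[8-hydroxy-2,2-dimethyl-5-(3-methylbut-2-en-1-yl)chroman-6-yl]prop-2-en-1-one
Conditions: KOH (aq, excess), EtOH, rt; AcOH quench
Reagents that add atoms: none
Why: Claisen–Schmidt condensation; the free hydroxyl of 9 is meta to the formyl group and does not deactivate it as the phenoxide, and E1cB dehydration gives the thermodynamically favoured E-enone.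

**Step 10**
Reactants: 16 (E)-chalcone
Product: 18 3-hydroxy-2-[8-hydroxy-2,2-dimethyl-5-(3-methylbut-2-en-1-yl)chroman-6-yl]-5,7-bis(methoxymethoxy)-8-(2-methylbut-3-en-2-yl)-4H-chromen-4-one, via trans-dihydroflavonol 17 (not isolated)
Conditions: H2O2 (30% aq), NaOH (aq), MeOH–THF, 0 °C to rt
Reagents that add atoms: hydrogen peroxide OO
Why: Algar–Flynn–Oyamada reaction: the 2'-phenoxide should close 6-endo onto the β-carbon as the α-carbon is oxygenated by the hydroperoxide, giving trans-dihydroflavonol 17, whose two stereocentres are erased when excess alkaline H2O2 dehydrogenates it; the isolated alkenes are inert to this nucleophilic oxidant.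

**Step 11**
Reactants: 18 bis-MOM flavonol
Product: 19 broussoflavonol E
Conditions: HCl (aq, 3 M), MeOH, 40 °C
Reagents that add atoms: none
Why: Acid-catalysed acetal exchange of the two phenolic MOM ethers with methanol under conditions too mild to protonate the prenyl alkene or the vinyl group of the 1,1-dimethylallyl unit at a competitive rate.

**Compound list**

1 | vanillin (4-hydroxy-3-methoxybenzaldehyde) | COc1cc(C=O)ccc1O | starting material
2 | 3-[(dimethylamino)methyl]-4-hydroxy-5-methoxybenzaldehyde | COc1cc(C=O)cc(CN(C)C)c1O | intermediate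
3 | isobutene (2-methylpropene) | CC(C)=C | starting material
4 | 5-methoxy-3-methylidene-4-oxocyclohexa-1,5-diene-1-carbaldehyde (ortho-quinone methide) | C=C1C=C(C=O)C=C(OC)C1=O | intermediate
5 | 8-methoxy-2,2-dimethylchroman-6-carbaldehyde | COc1cc(C=O)cc2c1OC(C)(C)CC2 | intermediate
6 | 5-bromo-8-methoxy-2,2-dimethylchroman-6-carbaldehyde | COc1cc(C=O)c(Br)c2c1OC(C)(C)CC2 | intermediate
7 | tributyl(3-methylbut-2-en-1-yl)stannane | CCCC[Sn](CCCC)(CCCC)CC=C(C)C | starting material
8 | 8-methoxy-2,2-dimethyl-5-(3-methylbut-2-en-1-yl)chroman-6-carbaldehyde | COc1cc(C=O)c(CC=C(C)C)c2c1OC(C)(C)CC2 | intermediate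
9 | 8-hydroxy-2,2-dimethyl-5-(3-methylbut-2-en-1-yl)chroman-6-carbaldehyde | Oc1cc(C=O)c(CC=C(C)C)c2c1OC(C)(C)CC2 | intermediate
10 | 2,4,6-trihydroxyacetophenone | CC(=O)c1c(O)cc(O)cc1O | starting material
11 | prenyl bromide (1-bromo-3-methylbut-2-ene) | CC(C)=CCBr | starting material
12 | 1-{2,6-dihydroxy-4-[(3-methylbut-2-en-1-yl)oxy]phenyl}ethan-1-one | CC(=O)c1c(O)cc(OCC=C(C)C)cc1O | intermediate
13 | 2-acetyl-3,5-dihydroxy-6-(2-methylbut-3-en-2-yl)cyclohexa-2,4-dien-1-one (racemic Claisen dienone) | CC(=O)C1=C(O)C(C(C)(C)C=C)C(=O)C=C1O | intermediate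
14 | 1-[2,4,6-trihydroxy-3-(2-methylbut-3-en-2-yl)phenyl]ethan-1-one | CC(=O)c1c(O)cc(O)c(C(C)(C)C=C)c1O | intermediate
15 | 1-[2-hydroxy-4,6-bis(methoxymethoxy)-3-(2-methylbut-3-en-2-yl)phenyl]ethan-1-one | CC(=O)c1c(OCOC)cc(OCOC)c(C(C)(C)C=C)c1O | intermediate
16 | (E)-1-[2-hydroxy-4,6-bis(methoxymethoxy)-3-(2-methylbut-3-en-2-yl)phenyl]-3-[8-hydroxy-2,2-dimethyl-5-(3-methylbut-2-en-1-yl)chroman-6-yl]prop-2-en-1-one | C=CC(C)(C)c1c(O)c(C(=O)/C=C/c2cc(O)c3c(c2CC=C(C)C)CCC(C)(C)O3)c(OCOC)cc1OCOC | intermediate
17 | trans-3-hydroxy-2-[8-hydroxy-2,2-dimethyl-5-(3-methylbut-2-en-1-yl)chroman-6-yl]-5,7-bis(methoxymethoxy)-8-(2-methylbut-3-en-2-yl)chroman-4-one (racemic; 2S,3S enantiomer drawn) | C=CC(C)(C)c1c(OCOC)cc(OCOC)c2c1O[C@@H](c1cc(O)c3c(c1CC=C(C)C)CCC(C)(C)O3)[C@H](O)C2=O | intermediate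
18 | 3-hydroxy-2-[8-hydroxy-2,2-dimethyl-5-(3-methylbut-2-en-1-yl)chroman-6-yl]-5,7-bis(methoxymethoxy)-8-(2-methylbut-3-en-2-yl)-4H-chromen-4-one | C=CC(C)(C)c1c(OCOC)cc(OCOC)c2c(=O)c(O)c(-c3cc(O)c4c(c3CC=C(C)C)CCC(C)(C)O4)oc12 | intermediate
19 | broussoflavonol E (3,5,7-trihydroxy-2-[8-hydroxy-2,2-dimethyl-5-(3-methylbut-2-en-1-yl)chroman-6-yl]-8-(2-methylbut-3-en-2-yl)-4H-chromen-4-one) | C=CC(C)(C)c1c(O)cc(O)c2c(=O)c(O)c(-c3cc(O)c4c(c3CC=C(C)C)CCC(C)(C)O4)oc12 | target

**Step count and risks**

Total steps: 11. Longest linear sequence: 8 (steps 1–5, 9, 10, 11 from vanillin).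

The three steps most likely to fail:

1. Step 2 (key step). The ortho-quinone methide 4 forms slowly from an electron-poor phenol and may be consumed by self-cycloaddition or by re-addition of dimethylamine before the unactivated, volatile alkene intercepts it. The fallback closes the same C3–C4 bond by olefin metathesis; it sets out from 1 and comes back at 5. Vanillin 1 would be brominated (Br2, AcOH, rt) to 5-bromovanillin F1. Stille coupling with tributyl(vinyl)stannane (Pd(PPh3)4, PhMe, 100 °C) would give 4-hydroxy-3-methoxy-5-vinylbenzaldehyde F2. Branched-selective Tsuji–Trost etherification with tert-butyl 2-methylbut-3-en-2-yl carbonate (Pd(PPh3)4, THF, rt) would give 3-methoxy-4-[(2-methylbut-3-en-2-yl)oxy]-5-vinylbenzaldehyde F3. Ring-closing metathesis with second-generation Grubbs catalyst (CH2Cl2, 40 °C) would give 8-methoxy-2,2-dimethyl-2H-chromene-6-carbaldehyde F4. Hydrogenation of its styrenic double bond (H2, 1 atm, Pd/C, EtOAc, rt, stopped after one equivalent) would return to 5.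

2. Step 10. The phenoxide may close at the α-carbon (5-exo) instead of the β-carbon, diverting material to aurone-type products; the 6'-alkoxy group and the ortho-substituted ring B both encourage this. The fallback separates ring closure from C3 oxygenation; it sets out from 16 and comes back at 18. Oxidative cyclisation of chalcone 16 with catalytic I2 in DMSO (110 °C) would give 2-[8-hydroxy-2,2-dimethyl-5-(3-methylbut-2-en-1-yl)chroman-6-yl]-5,7-bis(methoxymethoxy)-8-(2-methylbut-3-en-2-yl)-4H-chromen-4-one F5. Deprotonation with LiN(iPr)2 (excess, THF, −78 °C; phenoxide formation, then C3-lithiation), trapping with B(OMe)3 and oxidation of the borate with H2O2/AcOH would return to 18.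

3. Step 8. Discrimination between the two chelated ortho hydroxyls may be poor, or over-alkylation may occur, giving the wrong bis-MOM isomer or the tris-ether. The fallback fixes the regiochemistry before the Claisen step; it sets out from 12 and comes back at 15. Ether 12 would be mono-protected (MOMCl 1.05 equiv, K2CO3, acetone, rt) to 1-{2-hydroxy-6-(methoxymethoxy)-4-[(3-methylbut-2-en-1-yl)oxy]phenyl}ethan-1-one F6. Claisen rearrangement (PhNEt2, 190 °C), directed to C3 by the bond fixation of the chelated 2-hydroxyacetophenone, would give 1-[2,4-dihydroxy-6-(methoxymethoxy)-3-(2-methylbut-3-en-2-yl)phenyl]ethan-1-one F7. Its only non-chelated hydroxyl (4-OH) would then be protected (MOMCl, K2CO3, acetone) to return to 15.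

**Further compounds**

F1 | step 2 | 5-bromovanillin (3-bromo-4-hydroxy-5-methoxybenzaldehyde) | COc1cc(C=O)cc(Br)c1O
F2 | step 2 | 4-hydroxy-3-methoxy-5-vinylbenzaldehyde | COc1cc(C=O)cc(C=C)c1O
F3 | step 2 | 3-methoxy-4-[(2-methylbut-3-en-2-yl)oxy]-5-vinylbenzaldehyde | COc1cc(C=O)cc(C=C)c1OC(C)(C)C=C
F4 | step 2 | 8-methoxy-2,2-dimethyl-2H-chromene-6-carbaldehyde | COc1cc(C=O)cc2c1OC(C)(C)C=C2
F5 | step 10 | 2-[8-hydroxy-2,2-dimethyl-5-(3-methylbut-2-en-1-yl)chroman-6-yl]-5,7-bis(methoxymethoxy)-8-(2-methylbut-3-en-2-yl)-4H-chromen-4-one | C=CC(C)(C)c1c(OCOC)cc(OCOC)c2c(=O)cc(-c3cc(O)c4c(c3CC=C(C)C)CCC(C)(C)O4)oc12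
F6 | step 8 | 1-{2-hydroxy-6-(methoxymethoxy)-4-[(3-methylbut-2-en-1-yl)oxy]phenyl}ethan-1-one | CC(=O)c1c(O)cc(OCC=C(C)C)cc1OCOC
F7 | step 8 | 1-[2,4-dihydroxy-6-(methoxymethoxy)-3-(2-methylbut-3-en-2-yl)phenyl]ethan-1-one | CC(=O)c1c(OCOC)cc(O)c(C(C)(C)C=C)c1O
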